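Each 4-methoxy-3-methyl-2-pyrone is disconnected at its O1–C6 bond. With the cyclobutane numbered C1 (CO2Me), C2 (CO2H), C3 (beside C2) and C4, pyrone atoms C5 and C6 become an alkyne on each quaternary carbon C3 and C4, and pyrone C2–C4 a tert-butyl (E)-3-methoxy-2-methylacrylate. A single gold-catalysed operation closes both pyrone rings by 6-endo attack of the ester carbonyl oxygen on the ring-bound alkyne carbon, with loss of isobutene. The precursor is a meso cyclobutane diyne whose C1 and C2 carry cis CH2OH groups tied up as an acetonide; its four stereocentres come from one anti [2+2] photoadduct, and the meso anhydride is opened enantioselectively at the end.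

Key step: step 8

Assumption: the sense of the quinidine-mediated methanolysis in step 13 is assigned by analogy with simple cis-fused bicyclic meso-anhydrides and is to be confirmed on the first run; quinine is expected to give the antipode.

Step 1
Reactants: 1 2,3-dimethylmaleic anhydride; 2 4,7-dihydro-2,2-dimethyl-1,3-dioxepine
Product: 3 meso cis-anti-cis photoadduct (cyclobutane fused at C3–C4 to the anhydride ring and at C1–C2 to the 2,2-dimethyl-1,3-dioxepane ring; CH3 on C3 and C4; the two rings on opposite faces)
Conditions: hν (Pyrex, 300–350 nm), acetophenone (sens.), 2 (3 equiv), MeCN, rt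
Reagents that add atoms: none
Why: Triplet-sensitised [2+2] photocycloaddition of a maleic anhydride to a cyclic cis-alkene, in which both ring fusions close cis and the 1,4-biradical should close on the face away from the dioxepane, so that the anti adduct sets all four ring stereocentres at once (methyls syn to the CH2O arms, carbonyl carbons anti).

Step 2
Reactants: 3 meso cis-anti-cis photoadduct
Product: 4 meso diol (C3 and C4 each bear CH3 and CH2OH; the CH2OH groups are trans to the acetonide-bridged CH2O arms on C1 and C2)
Conditions: LiAlH4, THF, 0 °C → reflux; Fieser work-up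
Reagents that add atoms: none
Why: Hydride reduction of a cyclic anhydride to the 1,4-diol, to which the ketal is inert and which touches no stereocentre.

Step 3
Reactants: 4 meso diol
Product: 5 meso dialdehyde (CHO in place of each CH2OH on C3 and C4)
Conditions: (COCl)2, DMSO, CH2Cl2, −78 °C; Et3N, −78 → 0 °C
Reagents that add atoms: none
Why: Swern oxidation, in which both neopentyl alcohols are activated before base is added so that no lactol can form, giving a dialdehyde that has no α-hydrogen and therefore cannot enolise or epimerise.

Step 4
Reactants: 5 meso dialdehyde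
Product: 6 meso diyne (ethynyl on C3 and on C4; both alkynes trans to the CH2O arms)
Conditions: dimethyl (1-diazo-2-oxopropyl)phosphonate, K2CO3, MeOH, 0 °C → rt
Reagents that add atoms: dimethyl (1-diazo-2-oxopropyl)phosphonate, CC(=O)C(=[N+]=[N-])P(=O)(OC)OC
Why: Seyferth–Gilbert homologation in the Ohira–Bestmann variant, which accepts α-quaternary non-enolisable aldehydes and adds a single slim carbon at each crowded centre, and which is run no warmer than rt because cis-1,2-dialkynylcyclobutanes are liable to thermal [3,3] rearrangement.

Step 5
Reactants: 6 meso diyne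
Product: 8 meso bis(Weinreb ynamide) (each alkyne terminus carries C(=O)N(OMe)Me), via dilithium diacetylide 7 (not isolated)
Conditions: n-BuLi (2.2 equiv), THF, −78 °C; then ClC(=O)N(OMe)Me, −78 → 0 °C
Reagents that add atoms: N-methoxy-N-methylcarbamoyl chloride, CON(C)C(=O)Cl
Why: Deprotonation of the terminal alkynes followed by C-acylation of the acetylide with a carbamoyl chloride, an electrophile that reacts once only.

Step 6
Reactants: 8 meso bis(Weinreb ynamide); 9 tert-butyl propanoate
Product: 12 bis(β-keto ester) (each alkyne terminus carries C(=O)CH(CH3)CO2t-Bu; mixture of epimers at the two α-carbons), via lithium enolate 10 (not isolated), via bis-lithium tetrahedral adduct 11 (not isolated)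
Conditions: 9 (3 equiv), LiN(i-Pr)2 (3 equiv), THF, −78 °C; then 8, −78 → −40 °C; aq. NH4Cl
Reagents that add atoms: none
Why: Crossed Claisen-type acylation of an ester enolate by a Weinreb amide, whose chelated tetrahedral adduct holds until the quench so that over-addition is excluded, while the two new α-stereocentres are of no consequence because step 7 erases them.

Step 7
Reactants: 12 bis(β-keto ester)
Product: 13 meso bis(enol ether) diyne (an (E)-5-tert-butoxy-3-methoxy-4-methyl-5-oxopent-3-en-1-yn-1-yl group on C3 and on C4)
Conditions: Me2SO4, Cs2CO3, DMF, 0 °C → rt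
Reagents that add atoms: dimethyl sulfate, COS(=O)(=O)OC
Why: O-alkylation of a β-keto ester enolate by a hard electrophile in a dissociating solvent, where the loosely paired caesium enolate is expected to react in its extended form (enolate oxygen anti to the ester, slim alkyne syn to it) to give the (E) enol ether, which should also be the more stable isomer, and where the tertiary α-carbon disfavours C-methylation.

Step 8
Reactants: 13 meso bis(enol ether) diyne
Product: 14 meso bis(pyrone) acetonide (4-methoxy-3-methyl-2-oxo-2H-pyran-6-yl on C3 and on C4)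
Conditions: Ph3PAuNTf2 (10 mol%), CH2Cl2, 4 Å MS, rt
Reagents that add atoms: none
Why: Cationic monovalent gold coordinates each alkyne, and the carbonyl oxygen of the tert-butyl ester, held on the same side of the enol ether double bond as the alkyne, adds anti to gold at the alkyne carbon bound to the cyclobutane, giving a 2-tert-butoxypyrylium vinylgold species that loses isobutene and is protodeaurated at C5. The closest known reaction type is the gold-catalysed cyclisation of tert-butyl 2-en-4-ynoates and 3-oxoalk-4-ynoates to 2-pyrones. Each of the two rings closes in the 6-endo-dig mode through its O1–C6 bond; no stereocentre is formed and the four existing ones take no part. The selectivity needed is 6-endo over 5-exo attack: the (E) geometry places the carbonyl oxygen over the distal alkyne carbon, and that carbon, δ to the ester and bearing a tertiary alkyl group, accepts positive charge better than the proximal one. Dry, nucleophile-free conditions at rt should keep the dioxepane acetonide and the enol ethers intact and leave no room for thermal rearrangement of the diyne.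

Step 9
Reactants: 14 meso bis(pyrone) acetonide
Product: 15 meso bis(pyrone) diol (free CH2OH on C1 and on C2)
Conditions: AcOH/H2O (4:1), rt
Reagents that add atoms: none
Why: Acid-catalysed ketal hydrolysis, in which the seven-membered acetonide is far more labile than the 4-methoxy-2-pyrone, a vinylogous ester that should survive dilute acid.

Step 10
Reactants: 15 meso bis(pyrone) diol
Product: 16 meso cis-dialdehyde (CHO on C1 and on C2; used crude)
Conditions: (COCl)2, DMSO, CH2Cl2, −78 °C; i-Pr2NEt, −78 → −40 °C; cold pH 7 buffer
Reagents that add atoms: none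
Why: Swern oxidation, where activation of both alcohols before base addition avoids lactol and lactone formation, and a hindered base at low temperature with immediate use of the crude product should limit epimerisation at C1 and C2.

Step 11
Reactants: 16 meso cis-dialdehyde
Product: 17 meso cis-diacid (CO2H on C1 and on C2)
Conditions: NaClO2, NaH2PO4, 2-methyl-2-butene, t-BuOH/H2O, 0 °C → rt
Reagents that add atoms: sodium chlorite, [Na+].[O-]Cl=O
Why: Pinnick oxidation, which at buffered pH oxidises only the aldehydes without epimerising C1 and C2, the alkene scavenger removing HOCl before it can chlorinate pyrone C5.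

Step 12
Reactants: 17 meso cis-diacid
Product: 18 meso cyclic anhydride (five-membered anhydride across C1–C2)
Conditions: (CF3CO)2O, CH2Cl2, 0 °C → rt; evaporate
Reagents that add atoms: none
Why: Cyclodehydration of a cis-1,2-diacid to its five-membered anhydride, which only the cis isomer can form and which is done without heating to spare the strained bis(pyronyl)cyclobutane.

Step 13
Reactants: 18 meso cyclic anhydride
Product: 19 target hemiester (C1 CO2Me, R; C2 CO2H, S; C3 R; C4 S)
Conditions: quinidine (1.1 equiv), MeOH (3 equiv), toluene, −55 °C; 1 M HCl work-up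
Reagents that add atoms: methanol, CO
Why: Cinchona-alkaloid-mediated enantioselective methanolysis of a meso anhydride, in which the alkaloid (general base through its quinuclidine nitrogen) should direct methanol to the enantiotopic carbonyl group on C1, so that the absolute configuration of all four ring carbons is fixed by group selection without any stereocentre being touched.

Compound list
1 | 2,3-dimethylmaleic anhydride | CC1=C(C)C(=O)OC1=O | starting material
2 | 4,7-dihydro-2,2-dimethyl-1,3-dioxepine | CC1(C)OCC=CCO1 | starting material
3 | meso cis-anti-cis photoadduct (anhydride across C3–C4, dioxepane across C1–C2, rings anti, methyls syn to the CH2O arms) | CC1(C)OC[C@@H]2[C@H](CO1)[C@@](C)(C(=O)OC3=O)[C@]23C | intermediate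
4 | meso diol (CH3 and CH2OH on C3 and C4; CH2OH trans to the CH2O arms) | CC1(C)OC[C@@H]2[C@H](CO1)[C@@](C)(CO)[C@@]2(C)CO | intermediate
5 | meso dialdehyde | CC1(C)OC[C@@H]2[C@H](CO1)[C@@](C)(C=O)[C@@]2(C)C=O | intermediate
6 | meso diyne (ethynyl on C3 and C4) | CC1(C)OC[C@@H]2[C@H](CO1)[C@@](C)(C#C)[C@@]2(C)C#C | intermediate
7 | dilithium diacetylide of 6 (not isolated) | CC1(C)OC[C@@H]2[C@H](CO1)[C@@](C)(C#C[Li])[C@@]2(C)C#C[Li] | intermediate
8 | meso bis(Weinreb ynamide) | CC1(C)OC[C@@H]2[C@H](CO1)[C@@](C)(C#CC(=O)N(C)OC)[C@@]2(C)C#CC(=O)N(C)OC | intermediate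
9 | tert-butyl propanoate | CCC(=O)OC(C)(C)C | starting material
10 | lithium enolate of tert-butyl propanoate (not isolated; geometry of no consequence) | CC=C(O[Li])OC(C)(C)C | intermediate
11 | bis-lithium tetrahedral adduct of 10 with 8 (not isolated; new centres unassigned) | CC1(C)OC[C@@H]2[C@H](CO1)[C@@](C)(C#CC(O[Li])(N(C)OC)C(C)C(=O)OC(C)(C)C)[C@@]2(C)C#CC(O[Li])(N(C)OC)C(C)C(=O)OC(C)(C)C | intermediate
12 | bis(tert-butyl 2-methyl-3-oxopent-4-ynoate) on C3 and C4 (mixture of α-epimers) | CC1(C)OC[C@@H]2[C@H](CO1)[C@@](C)(C#CC(=O)C(C)C(=O)OC(C)(C)C)[C@@]2(C)C#CC(=O)C(C)C(=O)OC(C)(C)C | intermediate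
13 | meso bis[(E)-5-tert-butoxy-3-methoxy-4-methyl-5-oxopent-3-en-1-yn-1-yl] diyne, acetonide (key-step precursor) | CC1(C)OC[C@@H]2[C@H](CO1)[C@@](C)(C#C/C(OC)=C(/C)C(=O)OC(C)(C)C)[C@@]2(C)C#C/C(OC)=C(/C)C(=O)OC(C)(C)C | intermediate
14 | meso bis(4-methoxy-3-methyl-2-oxo-2H-pyran-6-yl) acetonide (key-step product) | CC1(C)OC[C@@H]2[C@H](CO1)[C@@](C)(c3cc(OC)c(C)c(=O)o3)[C@@]2(C)c4cc(OC)c(C)c(=O)o4 | intermediate
15 | meso bis(pyrone) diol | OC[C@@H]1[C@H](CO)[C@@](C)(c2cc(OC)c(C)c(=O)o2)[C@@]1(C)c3cc(OC)c(C)c(=O)o3 | intermediate
16 | meso bis(pyrone) cis-dialdehyde | O=C[C@@H]1[C@H](C=O)[C@@](C)(c2cc(OC)c(C)c(=O)o2)[C@@]1(C)c3cc(OC)c(C)c(=O)o3 | intermediate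
17 | meso bis(pyrone) cis-diacid | OC(=O)[C@@H]1[C@H](C(=O)O)[C@@](C)(c2cc(OC)c(C)c(=O)o2)[C@@]1(C)c3cc(OC)c(C)c(=O)o3 | intermediate
18 | meso bis(pyrone) cyclic anhydride across C1–C2 | O=C1OC(=O)[C@@H]2[C@H]1[C@@](C)(c3cc(OC)c(C)c(=O)o3)[C@@]2(C)c4cc(OC)c(C)c(=O)o4 | intermediate
19 | CNP0481603.1: cis-hemiester with C1 (CO2Me) R, C2 (CO2H) S, C3 R, C4 S; methyls cis to the carboxyl groups, pyronyls trans | COC(=O)[C@@H]1[C@H](C(=O)O)[C@@](C)(c2cc(OC)c(C)c(=O)o2)[C@@]1(C)c3cc(OC)c(C)c(=O)o3 | target

Total step count: 13. Longest linear sequence: 13 steps (from 1 or 2 to 19; 9 enters in step 6).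

Steps most likely to fail

Step 8 (double gold cyclisation). The second closure may stall at the crowded vicinal quaternary centres, 5-exo closure may compete, or adventitious acid may strip the acetonide and expose hydroxyl groups to the gold-activated alkynes. The fallback replaces π-acid catalysis by electrophilic halolactonisation. It sets out from 13: ICl with NaHCO3 in CH2Cl2 (−78 → 0 °C) should induce 6-endo iodolactonisation with loss of the tert-butyl groups, giving the bis(5-iodo-4-methoxy-3-methyl-2-pyron-6-yl) acetonide F1. Hydrodeiodination with Bu3SnH and Pd(PPh3)4 (zerovalent palladium) in THF at rt then returns to the route at 14.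

Step 7 (O-methylation). Control of the enol ether geometry may be poor, and C-methylation may compete. The fallback reverses the order of ring closure and methylation and sets out from 12. Ph3PAuNTf2 in MeNO2 at rt should cyclise the β-keto esters themselves (the established 6-endo closure of tert-butyl 3-oxoalk-4-ynoates with loss of isobutene) to the bis(4-hydroxy-3-methyl-2-pyron-6-yl) acetonide F2. Me2SO4 and K2CO3 in acetone at rt then methylate the 4-hydroxyl groups, and the route is rejoined at 14. The cost is a possible share of 2-methoxy-4-pyrone isomer to be removed.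

Step 13 (desymmetrisation). Discrimination of the enantiotopic carbonyl groups may be low or of the opposite sense on this hindered anhydride, and solubility at −55 °C may be poor. The fallback gives up catalyst control for resolution and sets out from 18. MeOH with catalytic DMAP in CH2Cl2 at rt should open the anhydride without selectivity to the racemic hemiester, that is 19 together with its antipode, the (C1 S, C2 R, C3 S, C4 R) hemiester F3. Preparative chromatography on a chiral stationary phase separates the two and returns to the route at 19, the configuration being assigned by X-ray or ECD.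

Further compounds
F1 | step 8 | meso bis(5-iodo-4-methoxy-3-methyl-2-oxo-2H-pyran-6-yl) acetonide | CC1(C)OC[C@@H]2[C@H](CO1)[C@@](C)(c3c(I)c(OC)c(C)c(=O)o3)[C@@]2(C)c4c(I)c(OC)c(C)c(=O)o4
F2 | step 7 | meso bis(4-hydroxy-3-methyl-2-oxo-2H-pyran-6-yl) acetonide | CC1(C)OC[C@@H]2[C@H](CO1)[C@@](C)(c3cc(O)c(C)c(=O)o3)[C@@]2(C)c4cc(O)c(C)c(=O)o4
F3 | step 13 | antipode of 19 (C1 S, C2 R, C3 S, C4 R) | COC(=O)[C@H]1[C@@H](C(=O)O)[C@](C)(c2cc(OC)c(C)c(=O)o2)[C@]1(C)c3cc(OC)c(C)c(=O)o3
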